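All runs were computed with made-up constants; the scatter is artificial.

Take the last reading of each earlier run and ask how long the electrophile took to halve; a reading needs no mechanism.

| flask | electrophile | nucleophile | free base | remark | time |
|---|---|---|---|---|---|
| delta | 0.050 M | 0.050 M | 0.027 M | run made earlier |  |
| beta | 0.050 M | 0.050 M | 0.067 M | run made earlier |  |
| green | 0.050 M | 0.0500 M | 0.0500 M |  | 80 min |
| red | 0.050 M | 0.0500 M | 0.0750 M |  | 80 min |

| run | time / min | electrophile / % | target / % |
|---|---|---|---|
| delta | 12.0 | 54 | 34 |
| delta | 25.0 | 34 | 47 |
| delta | 30.0 | 32 | 50 |
| delta | 50.0 | 22 | 59 |
| delta | 60.0 | 18 | 64 |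
| beta | 5.00 | 71 | 22 |
| beta | 8.00 | 60 | 25 |
| beta | 15.0 | 45 | 40 |
| beta | 30.0 | 26 | 52 |
| beta | 60.0 | 17 | 65 |

(scatter of a reading: 2 percentage points)

- part of the electrophile that has reacted at the end, green
- part of the electrophile that has reacted at the end, red
- what raising the concentration of free base from its lowest to its highest value here does to the part of the electrophile that has reacted (changes below 5 percentage points count as none) (no change / it falls / it rises)

- in percentages every species weighs as the electrophile in it: one homo dimer counts as two
- what may be going on: electrophile + nucleophile <-> acid set free + target; nucleophile + acid set free <-> protonated nucleophile; acid set free + free base <-> salt of the base; 2 electrophile -> homo dimer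

Both runs charged electrophile and nucleophile equally, so I treated the loss as second order and used the half-time, the time in which such a loss takes the electrophile to half of what was charged. It is a second-order half-life, and each further stretch of that length counts as one more half-time. I got it twice, from runs with different amounts of free base:

half-time = time × part left / part gone

delta: 13.2 min

beta: 12.3 min

The two last readings stood 1 percentage point apart against a scatter of 2 points, so I trusted both ways and took the mean, 12.7 min.

part left = 1 / (1 + number of half-times)

Green's 80 min held 6.28 half-times, so I reckoned 13.7 % left and 86.3 % reacted. I expected the same for red, although its free base stood above beta's. Delta's and beta's half-times taken separately gave 85.9 % and 86.7 %, a spread of 0.80 points against the 5 points that counts as a change, so I expected none.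

The forecast gave 86 % for green and 87 % for red, the red figure above mine, with no change, in its words “Base has no meaningful effect”.

The flasks gave 88.3 % for green and 89.4 % for red, a change of 1.1 points, which is no change.

    electrophile + nucleophile ⇌ acid set free + target (K = 0.520, k = 0.0190 L mol⁻¹ s⁻¹)
    nucleophile + acid set free ⇌ protonated nucleophile, settled at all times (K = 1.90 × 10⁵ L mol⁻¹)
    acid set free + free base ⇌ salt of the base, settled at all times (K = 3.80 × 10⁵ L mol⁻¹)
    2 electrophile → homo dimer (k = 0.00330 L mol⁻¹ s⁻¹)

Green ended with 45.3 % of its free base unbound and red with 59.4 %. My half-time had put the electrophile left in green at 13.7 %, where 12 % stood. Red also charged electrophile and nucleophile equally, so I used the half-time again for red at 40.0 min: 3.15 half-times put the electrophile left at 24.1 %. Red held 22.0 % of its electrophile at that time.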